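## Retrosynthetic overview

1. The strategy rests on the open 1,2-diarylpropane-1,3-diol arm. Its C1 carries OH and the 4-hydroxy-3-methoxyphenyl ring; its C2 carries CH2OH and ring B (the 2-hydroxy-3-methoxyphenyl ring tied through CH2 to the lactone α-carbon). Cutting both aryl–C bonds leaves a (Z)-C1=C2 alkenylboron unit whose boron becomes the C1 hydroxyl.
2. Key disconnection: three-component conjunctive coupling of 4-benzyloxy-3-methoxyphenyllithium, a (Z)-3-silyloxypropenylboronic ester, and the ring-B aryl bromide of the complete lactone fragment. The boronic ester carries the hindered "mac" diol instead of pinacol, because pinacol esters of β-substituted alkenylboronates mainly undergo direct Suzuki coupling. C–B oxidation, desilylation and hydrogenolysis follow.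
3. Lactone fragment: trans α-benzylation of the (S)-β-(dihydrobenzofuranylmethyl)butyrolactone with 4-benzyloxy-3-bromo-5-methoxybenzyl bromide. The lactone comes from auxiliary-controlled alkylation of a pent-4-enoyl oxazolidinone with the dihydrobenzofuran benzylic bromide, then reduction, alkene cleavage and lactol oxidation.
4. Dihydrobenzofuran: rhodium-carbene 1,5 C–H insertion of an aryldiazoacetate built on 5-bromovanillin, then epimerisation at C3 to trans.
5. Ring order: the dihydrofuran ring of the benzofuran first (step 9), the butyrolactone second (steps 18 and 19); the key step closes no ring.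

Key step: step 25

Assumption (remark on the chemistry): the sense of induction of Rh2(S-PTTL)4 in step 9 and of the (Rp,Rp)-MandyPhos ligand in step 25 is taken by analogy with simpler substrates; if a pilot run shows the opposite sense, the antipodal catalyst is used with no other change.

Abbreviations used in names: Ar = 4-(benzyloxy)-3-methoxyphenyl; DHB = (2R,3S)-2-Ar-3-{[(tert-butyldiphenylsilyl)oxy]methyl}-7-methoxy-2,3-dihydro-1-benzofuran-5-yl; B(mac) = boron bound to the cis-1,2-dimethylacenaphthene-1,2-diolate; TBS = tert-butyldimethylsilyl; TBDPS = tert-butyldiphenylsilyl.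

## Route

Step 1
Reactants: 1 5-bromovanillin
Product: 2 4-(benzyloxy)-3-bromo-5-methoxybenzaldehyde
Conditions: BnBr, K2CO3, DMF, 60 °C
Reagents that add atoms: benzyl bromide, BrCc1ccccc1
Why: Williamson etherification of the acidic phenoxide with a benzylic bromide is routine and protects the phenol that will sit ortho to the coupling site, with no stereocentre formed.

Step 2
Reactants: 2 4-(benzyloxy)-3-bromo-5-methoxybenzaldehyde
Product: 3 [4-(benzyloxy)-3-bromo-5-methoxyphenyl]methanol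
Conditions: NaBH4, MeOH/THF, 0 °C
Reagents that add atoms: none
Why: Borohydride reduction of the aryl aldehyde is chemoselective in the presence of the aryl bromide and the benzyl ether.

Step 3
Reactants: 3 [4-(benzyloxy)-3-bromo-5-methoxyphenyl]methanol
Product: 4 2-(benzyloxy)-1-bromo-5-(bromomethyl)-3-methoxybenzene
Conditions: PBr3, CH2Cl2, 0 °C
Reagents that add atoms: phosphorus tribromide, BrP(Br)Br
Why: Substitution of the benzylic alcohol by bromide with PBr3 is a standard reaction and gives the electrophile for the later lactone alkylation.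

Step 4
Reactants: 1 5-bromovanillin; 5 [4-(benzyloxy)-3-methoxyphenyl]methanol
Product: 6 4-(Ar-methoxy)-3-bromo-5-methoxybenzaldehyde
Conditions: PPh3, DIAD, THF, 0 °C to rt
Reagents that add atoms: none
Why: Mitsunobu etherification joins the acidic phenol (activated by the ortho bromine and para formyl group) to the primary benzylic alcohol under neutral conditions, installing the ArCH2–O unit whose C–H bond is inserted in step 9.

Step 5
Reactants: 6 4-(Ar-methoxy)-3-bromo-5-methoxybenzaldehyde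
Product: 7 [4-(Ar-methoxy)-3-bromo-5-methoxyphenyl]methanol
Conditions: NaBH4, MeOH/THF, 0 °C
Reagents that add atoms: none
Why: Borohydride reduction converts the aldehyde into the benzylic alcohol that later becomes the alkylating handle, leaving the aryl bromide and both ethers intact.

Step 6
Reactants: 7 [4-(Ar-methoxy)-3-bromo-5-methoxyphenyl]methanol
Product: 8 {[4-(Ar-methoxy)-3-bromo-5-methoxyphenyl]methoxy}(tert-butyl)dimethylsilane
Conditions: TBSCl, imidazole, DMF, rt
Reagents that add atoms: tert-butyldimethylsilyl chloride, CC(C)(C)[Si](C)(C)Cl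
Why: Silylation masks the benzylic alcohol against the organozinc, diazo, carbene and hydride steps that follow.

Step 7
Reactants: 8 {[4-(Ar-methoxy)-3-bromo-5-methoxyphenyl]methoxy}(tert-butyl)dimethylsilane
Product: 9 tert-butyl 2-[2-(Ar-methoxy)-5-{[(tert-butyldimethylsilyl)oxy]methyl}-3-methoxyphenyl]acetate
Conditions: BrZnCH2CO2t-Bu, Pd(dba)2 (2 mol %), Q-Phos [1,2,3,4,5-pentaphenyl-1'-(di-tert-butylphosphino)ferrocene] (2 mol %), THF, rt to 50 °C
Reagents that add atoms: (2-tert-butoxy-2-oxoethyl)zinc bromide, CC(C)(C)OC(=O)C[Zn]Br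
Why: Palladium-catalysed α-arylation of a zinc ester enolate (Reformatsky–Negishi coupling) tolerates silyl and benzyl ethers and works on electron-rich ortho-alkoxy aryl bromides with a bulky electron-rich phosphine.

Step 8
Reactants: 9 tert-butyl 2-[2-(Ar-methoxy)-5-{[(tert-butyldimethylsilyl)oxy]methyl}-3-methoxyphenyl]acetate
Product: 10 tert-butyl 2-diazo-2-[2-(Ar-methoxy)-5-{[(tert-butyldimethylsilyl)oxy]methyl}-3-methoxyphenyl]acetate
Conditions: p-ABSA, DBU, MeCN, 0 °C to rt
Reagents that add atoms: 4-acetamidobenzenesulfonyl azide, CC(=O)Nc1ccc(cc1)S(=O)(=O)N=[N+]=[N-]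
Why: Regitz diazo transfer to the acidic benzylic methylene of an arylacetate gives the donor/acceptor diazo ester.

Step 9
Reactants: 10 tert-butyl 2-diazo-2-[2-(Ar-methoxy)-5-{[(tert-butyldimethylsilyl)oxy]methyl}-3-methoxyphenyl]acetate
Product: 11 tert-butyl (2R,3S)-2-Ar-5-{[(tert-butyldimethylsilyl)oxy]methyl}-7-methoxy-2,3-dihydro-1-benzofuran-3-carboxylate (cis)
Conditions: Rh2(S-PTTL)4 {dirhodium tetrakis[N-phthaloyl-(S)-tert-leucinate]} (1 mol %), toluene, −60 °C
Reagents that add atoms: none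
Why: The rhodium donor/acceptor carbene inserts intramolecularly (1,5) into the ether-activated benzylic C–H bond and closes the dihydrofuran ring, the chiral carboxylate ligands choosing between the two enantiotopic C–H bonds so that C2 is set as R, while the cis ester that should predominate has its C3 corrected in step 10.

Step 10
Reactants: 11 tert-butyl (2R,3S)-2-Ar-5-{[(tert-butyldimethylsilyl)oxy]methyl}-7-methoxy-2,3-dihydro-1-benzofuran-3-carboxylate (cis)
Product: 12 tert-butyl (2R,3R)-2-Ar-5-{[(tert-butyldimethylsilyl)oxy]methyl}-7-methoxy-2,3-dihydro-1-benzofuran-3-carboxylate (trans)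
Conditions: t-BuOK (0.2 equiv), t-BuOH/THF, 0 °C to rt
Reagents that add atoms: none
Why: Catalytic alkoxide epimerises the ester α-carbon C3 through its enolate to the thermodynamically preferred trans isomer, while C2 is not touched.

Step 11
Reactants: 12 tert-butyl (2R,3R)-2-Ar-5-{[(tert-butyldimethylsilyl)oxy]methyl}-7-methoxy-2,3-dihydro-1-benzofuran-3-carboxylate (trans)
Product: 13 [(2R,3S)-2-Ar-5-{[(tert-butyldimethylsilyl)oxy]methyl}-7-methoxy-2,3-dihydro-1-benzofuran-3-yl]methanol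
Conditions: LiAlH4, THF, 0 °C
Reagents that add atoms: none
Why: Hydride reduction of the ester to the primary alcohol leaves the silyl ether, the benzyl ether and both ring stereocentres unchanged.

Step 12
Reactants: 13 [(2R,3S)-2-Ar-5-{[(tert-butyldimethylsilyl)oxy]methyl}-7-methoxy-2,3-dihydro-1-benzofuran-3-yl]methanol
Product: 14 (2R,3S)-2-Ar-5-{[(tert-butyldimethylsilyl)oxy]methyl}-3-{[(tert-butyldiphenylsilyl)oxy]methyl}-7-methoxy-2,3-dihydro-1-benzofuran
Conditions: TBDPSCl, imidazole, DMF, rt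
Reagents that add atoms: tert-butyldiphenylsilyl chloride, CC(C)(C)[Si](Cl)(c1ccccc1)c1ccccc1
Why: Silylation with the acid-stable TBDPS group differentiates this primary alcohol from the TBS-protected benzylic one.

Step 13
Reactants: 14 (2R,3S)-2-Ar-5-{[(tert-butyldimethylsilyl)oxy]methyl}-3-{[(tert-butyldiphenylsilyl)oxy]methyl}-7-methoxy-2,3-dihydro-1-benzofuran
Product: 15 DHB-methanol
Conditions: PPTS (cat.), MeOH, rt
Reagents that add atoms: none
Why: Mild acid-catalysed methanolysis removes a primary TBS ether far faster than a TBDPS ether, so only the benzylic alcohol is freed.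

Step 14
Reactants: 15 DHB-methanol
Product: 16 DHB-methyl bromide [(2R,3S)-2-Ar-5-(bromomethyl)-3-{[(tert-butyldiphenylsilyl)oxy]methyl}-7-methoxy-2,3-dihydro-1-benzofuran]
Conditions: CBr4, PPh3, CH2Cl2, 0 °C; used crude
Reagents that add atoms: carbon tetrabromide, BrC(Br)(Br)Br
Why: Appel bromination converts the benzylic alcohol into the bromide under neutral conditions that spare the silyl ether and the electron-rich benzylic ether system.

Step 15
Reactants: 17 (S)-4-benzyl-1,3-oxazolidin-2-one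
Product: 18 (S)-4-benzyl-3-(pent-4-enoyl)-1,3-oxazolidin-2-one
Conditions: pent-4-enoyl chloride, Et3N, DMAP (cat.), CH2Cl2, 0 °C to rt
Reagents that add atoms: pent-4-enoyl chloride, C=CCCC(Cl)=O
Why: DMAP-catalysed N-acylation of the oxazolidinone by an acid chloride gives the imide needed for auxiliary-controlled alkylation.

Step 16
Reactants: 18 (S)-4-benzyl-3-(pent-4-enoyl)-1,3-oxazolidin-2-one; 16 DHB-methyl bromide
Product: 20 (4S)-4-benzyl-3-[(2R)-2-(DHB-methyl)pent-4-enoyl]-1,3-oxazolidin-2-one, via sodium Z-enolate 19 (not isolated)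
Conditions: NaN(SiMe3)2, THF, −78 °C; then 16, −78 to −40 °C
Reagents that add atoms: none
Why: In this auxiliary-controlled (Evans) enolate alkylation the chelated Z sodium enolate is attacked by the reactive benzylic bromide on the face away from the C4 benzyl group, which sets the new centre as 2R, the future lactone C4 of S configuration.

Step 17
Reactants: 20 (4S)-4-benzyl-3-[(2R)-2-(DHB-methyl)pent-4-enoyl]-1,3-oxazolidin-2-one
Product: 21 (2R)-2-(DHB-methyl)pent-4-en-1-ol
Conditions: LiBH4, MeOH (1 equiv), Et2O, 0 °C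
Reagents that add atoms: none
Why: LiBH4 reduces the exocyclic imide carbonyl to the primary alcohol and releases the auxiliary without touching the stereocentre, the alkene or the silyl ether.

Step 18
Reactants: 21 (2R)-2-(DHB-methyl)pent-4-en-1-ol
Product: 23 (4S)-4-(DHB-methyl)oxolan-2-ol (both anomers), via hydroxy aldehyde 22 (not isolated)
Conditions: OsO4 (2 mol %), NaIO4, 2,6-lutidine, dioxane/H2O, rt
Reagents that add atoms: sodium periodate, [Na+].[O-]I(=O)(=O)=O
Why: Lemieux–Johnson cleavage of the terminal alkene gives the aldehyde, which the γ-hydroxyl traps as the five-membered lactol, an oxidation that fully O-alkylated electron-rich arenes tolerate.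

Step 19
Reactants: 23 (4S)-4-(DHB-methyl)oxolan-2-ol
Product: 24 (4S)-4-(DHB-methyl)oxolan-2-one
Conditions: Pr4N[RuO4] (5 mol %), NMO, 4 Å molecular sieves, CH2Cl2, rt
Reagents that add atoms: none
Why: Ley–Griffith oxidation converts the lactol into the γ-butyrolactone under neutral conditions without affecting the stereocentres.

Step 20
Reactants: 24 (4S)-4-(DHB-methyl)oxolan-2-one; 4 2-(benzyloxy)-1-bromo-5-(bromomethyl)-3-methoxybenzene
Product: 26 (3S,4S)-3-{[4-(benzyloxy)-3-bromo-5-methoxyphenyl]methyl}-4-(DHB-methyl)oxolan-2-one, via lithium lactone enolate 25 (not isolated)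
Conditions: LiN(SiMe3)2, THF, −78 °C; then 4, DMPU, −78 to −40 °C
Reagents that add atoms: none
Why: Alkylation of the lactone lithium enolate by the benzylic bromide occurs anti to the C4 substituent, as is general for β-substituted butyrolactones, and gives the trans-3,4-dibenzyl lactone with C3 of S configuration.

Step 21
Reactants: 27 4-bromo-2-methoxyphenol
Product: 28 1-(benzyloxy)-4-bromo-2-methoxybenzene
Conditions: BnBr, K2CO3, DMF, rt
Reagents that add atoms: benzyl bromide, BrCc1ccccc1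
Why: Williamson etherification protects the phenol so that bromine–lithium exchange can be carried out in step 25.

Step 22
Reactants: 29 acenaphthylene-1,2-dione
Product: 30 (1R,2S)-1,2-dimethyl-1,2-dihydroacenaphthylene-1,2-diol (cis, meso; mac diol)
Conditions: AlMe3 (4 equiv), toluene, 0 °C to rt; aq. HCl work-up; recrystallisation
Reagents that add atoms: trimethylaluminium, C[Al](C)C
Why: Double methyl addition to the 1,2-dione should give mainly the cis diol because the second methyl group enters anti to the bulky aluminium alkoxide formed first, and the meso diol is purified by crystallisation.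

Step 23
Reactants: 31 tert-butyldimethyl(prop-2-yn-1-yloxy)silane; 30 mac diol
Product: 35 tert-butyldimethyl{[3-B(mac)prop-2-yn-1-yl]oxy}silane, via lithium acetylide 32 (not isolated), via lithium alkynylborate 33 (not isolated), via diisopropyl alkynylboronate 34 (not isolated)
Conditions: n-BuLi, THF, −78 °C; B(Oi-Pr)3; HCl in Et2O, −78 °C to rt; then 30, rt, volatiles removed
Reagents that add atoms: triisopropyl borate, CC(C)OB(OC(C)C)OC(C)C
Why: Borylation of the lithium acetylide, acid release of the alkynyl diisopropyl boronate and transesterification with the diol is the standard route to alkynylboronic esters and is driven by removal of propan-2-ol.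

Step 24
Reactants: 35 tert-butyldimethyl{[3-B(mac)prop-2-yn-1-yl]oxy}silane
Product: 37 tert-butyldimethyl{[(Z)-3-B(mac)prop-2-en-1-yl]oxy}silane, via borazirconocene alkene 36 (not isolated)
Conditions: Cp2Zr(H)Cl, THF, rt; then H2O
Reagents that add atoms: none
Why: Syn hydrozirconation of an alkynylboronic ester with the Schwartz reagent places zirconium on the boron-bearing carbon, and stereoretentive protonolysis of the C–Zr bond then gives the Z alkenylboronate free of the E isomer.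

Step 25
Reactants: 28 1-(benzyloxy)-4-bromo-2-methoxybenzene; 37 tert-butyldimethyl{[(Z)-3-B(mac)prop-2-en-1-yl]oxy}silane; 26 (3S,4S)-3-{[4-(benzyloxy)-3-bromo-5-methoxyphenyl]methyl}-4-(DHB-methyl)oxolan-2-one
Product: 40 (3S,4S)-3-({4-(benzyloxy)-3-[(1S,2S)-1-Ar-1-B(mac)-3-[(tert-butyldimethylsilyl)oxy]propan-2-yl]-5-methoxyphenyl}methyl)-4-(DHB-methyl)oxolan-2-one, via aryllithium 38 (not isolated), via lithium boron ate complex 39 (not isolated)
Conditions: 28 (1.5 equiv), t-BuLi (3.0 equiv), Et2O, −78 °C; 37 (1.6 equiv), −78 °C to rt, then solvent exchange to THF; 26 (1.0 equiv), Pd(OAc)2 (5 mol %), (Rp,Rp)-MandyPhos ligand [1,1'-bis{bis(4-methoxy-3,5-dimethylphenyl)phosphino}-2,2'-bis{(S)-α-(dimethylamino)benzyl}ferrocene] (6 mol %), NaOTf (3 equiv), THF, 60 °C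
Reagents that add atoms: none
Why: Zerovalent palladium, formed in situ from Pd(OAc)2 and the bisphosphine, inserts into the C–Br bond of 26, NaOTf removes bromide so that the cationic arylpalladium binds the alkene of ate complex 39, this triggers an antiperiplanar 1,2-shift of the 4-benzyloxy-3-methoxyphenyl group from boron to C1 while C2 bonds to palladium, and stereoretentive reductive elimination forms the C2–aryl bond. The closest known reaction type is the enantio- and diastereoselective conjunctive cross-coupling of β-substituted alkenylboron ate complexes with aryl electrophiles, of which the Z alkene, the ortho-benzyloxy aryl bromide and the lactone are substrate extensions. No ring is closed. Anti addition of the two aryl groups across the Z alkene fixes the relative configuration of C1 and C2 (the anti arm of the target after oxidation), and the chiral ligand on palladium selects the alkene face and hence the absolute (1S,2S) configuration, overriding the remote stereocentres of 26. The step needs the metallate shift to beat direct Suzuki–Miyaura transfer of the alkenyl group, which the hindered mac diol on boron secures by slowing transmetallation, and it needs the lactone to survive, which is secured because all aryllithium is bound as the borate (37 in slight excess over 38) before 26 is added.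

Step 26
Reactants: 40 secondary B(mac) boronate
Product: 41 (3S,4S)-3-({4-(benzyloxy)-3-[(1S,2S)-1-Ar-3-[(tert-butyldimethylsilyl)oxy]-1-hydroxypropan-2-yl]-5-methoxyphenyl}methyl)-4-(DHB-methyl)oxolan-2-one
Conditions: 30% H2O2, NaHCO3, THF/H2O, 0 °C to rt; brief acidification to pH 4 on work-up
Reagents that add atoms: hydrogen peroxide, OO
Why: Peroxide oxidation of the C–B bond proceeds by 1,2-migration of carbon from boron to oxygen with retention at C1, and the bicarbonate buffer keeps the lactone closed.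

Step 27
Reactants: 41 silyl-protected secondary alcohol
Product: 42 (3S,4S)-3-({4-(benzyloxy)-3-[(1S,2S)-1-Ar-1,3-dihydroxypropan-2-yl]-5-methoxyphenyl}methyl)-4-{[(2R,3S)-2-Ar-3-(hydroxymethyl)-7-methoxy-2,3-dihydro-1-benzofuran-5-yl]methyl}oxolan-2-one
Conditions: Bu4NF, AcOH, THF, rt
Reagents that add atoms: none
Why: Fluoride cleaves both the TBS and the TBDPS ether, and buffering with acetic acid protects the lactone and the benzylic carbinol from base.

Step 28
Reactants: 42 tri-O-benzyl tetraol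
Product: 43 CNP0186558.3 (target)
Conditions: H2 (1 atm), 10% Pd/C, EtOAc/MeOH, rt, stopped at full conversion
Reagents that add atoms: none
Why: Hydrogenolysis of aryl benzyl ethers under neutral conditions at atmospheric pressure is much faster than cleavage of the benzylic C1–OH bond or of the ring C2–O bond, so the three phenols should be freed without loss of benzylic oxygen.

## Compound list

1 | 5-bromovanillin (3-bromo-4-hydroxy-5-methoxybenzaldehyde) | COc1cc(C=O)cc(Br)c1O | starting material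
2 | 4-(benzyloxy)-3-bromo-5-methoxybenzaldehyde | COc1cc(C=O)cc(Br)c1OCc1ccccc1 | intermediate
3 | [4-(benzyloxy)-3-bromo-5-methoxyphenyl]methanol | COc1cc(CO)cc(Br)c1OCc1ccccc1 | intermediate
4 | 2-(benzyloxy)-1-bromo-5-(bromomethyl)-3-methoxybenzene | COc1cc(CBr)cc(Br)c1OCc1ccccc1 | intermediate
5 | [4-(benzyloxy)-3-methoxyphenyl]methanol | COc1cc(CO)ccc1OCc1ccccc1 | starting material
6 | 4-(Ar-methoxy)-3-bromo-5-methoxybenzaldehyde | COc1cc(C=O)cc(Br)c1OCc1ccc(OCc2ccccc2)c(OC)c1 | intermediate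
7 | [4-(Ar-methoxy)-3-bromo-5-methoxyphenyl]methanol | COc1cc(CO)cc(Br)c1OCc1ccc(OCc2ccccc2)c(OC)c1 | intermediate
8 | {[4-(Ar-methoxy)-3-bromo-5-methoxyphenyl]methoxy}(tert-butyl)dimethylsilane | COc1cc(CO[Si](C)(C)C(C)(C)C)cc(Br)c1OCc1ccc(OCc2ccccc2)c(OC)c1 | intermediate
9 | tert-butyl 2-[2-(Ar-methoxy)-5-{[(tert-butyldimethylsilyl)oxy]methyl}-3-methoxyphenyl]acetate | COc1cc(CO[Si](C)(C)C(C)(C)C)cc(CC(=O)OC(C)(C)C)c1OCc1ccc(OCc2ccccc2)c(OC)c1 | intermediate
10 | tert-butyl 2-diazo-2-[2-(Ar-methoxy)-5-{[(tert-butyldimethylsilyl)oxy]methyl}-3-methoxyphenyl]acetate | COc1cc(CO[Si](C)(C)C(C)(C)C)cc(C(=[N+]=[N-])C(=O)OC(C)(C)C)c1OCc1ccc(OCc2ccccc2)c(OC)c1 | intermediate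
11 | tert-butyl (2R,3S)-2-Ar-5-{[(tert-butyldimethylsilyl)oxy]methyl}-7-methoxy-2,3-dihydro-1-benzofuran-3-carboxylate (cis) | CC(C)(C)[Si](C)(C)OCc1cc(OC)c2c(c1)[C@H](C(=O)OC(C)(C)C)[C@H](c1ccc(OCc3ccccc3)c(OC)c1)O2 | intermediate
12 | tert-butyl (2R,3R)-2-Ar-5-{[(tert-butyldimethylsilyl)oxy]methyl}-7-methoxy-2,3-dihydro-1-benzofuran-3-carboxylate (trans) | CC(C)(C)[Si](C)(C)OCc1cc(OC)c2c(c1)[C@@H](C(=O)OC(C)(C)C)[C@H](c1ccc(OCc3ccccc3)c(OC)c1)O2 | intermediate
13 | [(2R,3S)-2-Ar-5-{[(tert-butyldimethylsilyl)oxy]methyl}-7-methoxy-2,3-dihydro-1-benzofuran-3-yl]methanol | CC(C)(C)[Si](C)(C)OCc1cc(OC)c2c(c1)[C@@H](CO)[C@H](c1ccc(OCc3ccccc3)c(OC)c1)O2 | intermediate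
14 | (2R,3S)-2-Ar-5-{[(tert-butyldimethylsilyl)oxy]methyl}-3-{[(tert-butyldiphenylsilyl)oxy]methyl}-7-methoxy-2,3-dihydro-1-benzofuran | CC(C)(C)[Si](C)(C)OCc1cc(OC)c2c(c1)[C@@H](CO[Si](c3ccccc3)(c3ccccc3)C(C)(C)C)[C@H](c1ccc(OCc3ccccc3)c(OC)c1)O2 | intermediate
15 | DHB-methanol | OCc1cc(OC)c2c(c1)[C@@H](CO[Si](c3ccccc3)(c3ccccc3)C(C)(C)C)[C@H](c1ccc(OCc3ccccc3)c(OC)c1)O2 | intermediate
16 | DHB-methyl bromide | BrCc1cc(OC)c2c(c1)[C@@H](CO[Si](c3ccccc3)(c3ccccc3)C(C)(C)C)[C@H](c1ccc(OCc3ccccc3)c(OC)c1)O2 | intermediate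
17 | (S)-4-benzyl-1,3-oxazolidin-2-one | O=C1OC[C@H](Cc2ccccc2)N1 | starting material
18 | (S)-4-benzyl-3-(pent-4-enoyl)-1,3-oxazolidin-2-one | O=C1OC[C@H](Cc2ccccc2)N1C(=O)CCC=C | intermediate
19 | sodium (Z)-enolate of 18 | [Na+].O=C1OC[C@H](Cc2ccccc2)N1/C([O-])=C/CC=C | intermediate
20 | (4S)-4-benzyl-3-[(2R)-2-(DHB-methyl)pent-4-enoyl]-1,3-oxazolidin-2-one | O=C1OC[C@H](Cc2ccccc2)N1C(=O)[C@H](CC=C)Cc1cc(OC)c2c(c1)[C@@H](CO[Si](c3ccccc3)(c3ccccc3)C(C)(C)C)[C@H](c1ccc(OCc3ccccc3)c(OC)c1)O2 | intermediate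
21 | (2R)-2-(DHB-methyl)pent-4-en-1-ol | OC[C@H](CC=C)Cc1cc(OC)c2c(c1)[C@@H](CO[Si](c3ccccc3)(c3ccccc3)C(C)(C)C)[C@H](c1ccc(OCc3ccccc3)c(OC)c1)O2 | intermediate
22 | (3S)-4-DHB-3-(hydroxymethyl)butanal | OC[C@H](CC=O)Cc1cc(OC)c2c(c1)[C@@H](CO[Si](c3ccccc3)(c3ccccc3)C(C)(C)C)[C@H](c1ccc(OCc3ccccc3)c(OC)c1)O2 | intermediate
23 | (4S)-4-(DHB-methyl)oxolan-2-ol (anomer mixture) | OC1C[C@H](Cc2cc(OC)c3c(c2)[C@@H](CO[Si](c4ccccc4)(c4ccccc4)C(C)(C)C)[C@H](c2ccc(OCc4ccccc4)c(OC)c2)O3)CO1 | intermediate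
24 | (4S)-4-(DHB-methyl)oxolan-2-one | O=C1C[C@H](Cc2cc(OC)c3c(c2)[C@@H](CO[Si](c4ccccc4)(c4ccccc4)C(C)(C)C)[C@H](c2ccc(OCc4ccccc4)c(OC)c2)O3)CO1 | intermediate
25 | lithium enolate of 24 | [Li+].[O-]C1=C[C@H](Cc2cc(OC)c3c(c2)[C@@H](CO[Si](c4ccccc4)(c4ccccc4)C(C)(C)C)[C@H](c2ccc(OCc4ccccc4)c(OC)c2)O3)CO1 | intermediate
26 | (3S,4S)-3-{[4-(benzyloxy)-3-bromo-5-methoxyphenyl]methyl}-4-(DHB-methyl)oxolan-2-one | Brc1cc(C[C@@H]2C(=O)OC[C@H]2Cc2cc(OC)c3c(c2)[C@@H](CO[Si](c4ccccc4)(c4ccccc4)C(C)(C)C)[C@H](c2ccc(OCc4ccccc4)c(OC)c2)O3)cc(OC)c1OCc1ccccc1 | intermediate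
27 | 4-bromo-2-methoxyphenol | COc1cc(Br)ccc1O | starting material
28 | 1-(benzyloxy)-4-bromo-2-methoxybenzene | COc1cc(Br)ccc1OCc1ccccc1 | intermediate
29 | acenaphthylene-1,2-dione | O=C1C(=O)c2cccc3cccc1c23 | starting material
30 | (1R,2S)-1,2-dimethyl-1,2-dihydroacenaphthylene-1,2-diol (mac diol) | C[C@]1(O)c2cccc3cccc(c23)[C@@]1(C)O | intermediate
31 | tert-butyldimethyl(prop-2-yn-1-yloxy)silane | C#CCO[Si](C)(C)C(C)(C)C | starting material
32 | lithium acetylide of 31 | [Li]C#CCO[Si](C)(C)C(C)(C)C | intermediate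
33 | lithium triisopropoxy[3-(TBS-oxy)prop-1-ynyl]borate | [Li+].CC(C)O[B-](OC(C)C)(OC(C)C)C#CCO[Si](C)(C)C(C)(C)C | intermediate
34 | diisopropyl [3-(TBS-oxy)prop-1-ynyl]boronate | CC(C)OB(OC(C)C)C#CCO[Si](C)(C)C(C)(C)C | intermediate
35 | tert-butyldimethyl{[3-B(mac)prop-2-yn-1-yl]oxy}silane | CC(C)(C)[Si](C)(C)OCC#CB1O[C@@]2(C)c3cccc4cccc(c34)[C@@]2(C)O1 | intermediate
36 | 1-B(mac)-1-[chlorobis(cyclopentadienyl)zirconio]-3-(TBS-oxy)prop-1-ene (H and Zr cis) | CC(C)(C)[Si](C)(C)OC/C=C(\B1O[C@@]2(C)c3cccc4cccc(c34)[C@@]2(C)O1)[Zr](Cl)(C1C=CC=C1)C1C=CC=C1 | intermediate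
37 | tert-butyldimethyl{[(Z)-3-B(mac)prop-2-en-1-yl]oxy}silane | CC(C)(C)[Si](C)(C)OC/C=C\B1O[C@@]2(C)c3cccc4cccc(c34)[C@@]2(C)O1 | intermediate
38 | [4-(benzyloxy)-3-methoxyphenyl]lithium | [Li]c1ccc(OCc2ccccc2)c(OC)c1 | intermediate
39 | lithium Ar[(Z)-3-(TBS-oxy)prop-1-enyl]borate of the mac diol (configuration at boron not defined) | [Li+].CC(C)(C)[Si](C)(C)OC/C=C\[B-]1(c2ccc(OCc3ccccc3)c(OC)c2)O[C@@]2(C)c3cccc4cccc(c34)[C@@]2(C)O1 | intermediate
40 | (3S,4S)-3-({4-(benzyloxy)-3-[(1S,2S)-1-Ar-1-B(mac)-3-[(tert-butyldimethylsilyl)oxy]propan-2-yl]-5-methoxyphenyl}methyl)-4-(DHB-methyl)oxolan-2-one | COc1cc([C@@H](B5O[C@@]6(C)c7cccc8cccc(c78)[C@@]6(C)O5)[C@H](CO[Si](C)(C)C(C)(C)C)c2cc(C[C@@H]3C(=O)OC[C@H]3Cc3cc(OC)c4c(c3)[C@@H](CO[Si](c5ccccc5)(c5ccccc5)C(C)(C)C)[C@H](c3ccc(OCc5ccccc5)c(OC)c3)O4)cc(OC)c2OCc2ccccc2)ccc1OCc1ccccc1 | intermediate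
41 | (3S,4S)-3-({4-(benzyloxy)-3-[(1S,2S)-1-Ar-3-[(tert-butyldimethylsilyl)oxy]-1-hydroxypropan-2-yl]-5-methoxyphenyl}methyl)-4-(DHB-methyl)oxolan-2-one | COc1cc([C@@H](O)[C@H](CO[Si](C)(C)C(C)(C)C)c2cc(C[C@@H]3C(=O)OC[C@H]3Cc3cc(OC)c4c(c3)[C@@H](CO[Si](c5ccccc5)(c5ccccc5)C(C)(C)C)[C@H](c3ccc(OCc5ccccc5)c(OC)c3)O4)cc(OC)c2OCc2ccccc2)ccc1OCc1ccccc1 | intermediate
42 | (3S,4S)-3-({4-(benzyloxy)-3-[(1S,2S)-1-Ar-1,3-dihydroxypropan-2-yl]-5-methoxyphenyl}methyl)-4-{[(2R,3S)-2-Ar-3-(hydroxymethyl)-7-methoxy-2,3-dihydro-1-benzofuran-5-yl]methyl}oxolan-2-one | COc1cc([C@@H](O)[C@H](CO)c2cc(C[C@@H]3C(=O)OC[C@H]3Cc3cc(OC)c4c(c3)[C@@H](CO)[C@H](c3ccc(OCc5ccccc5)c(OC)c3)O4)cc(OC)c2OCc2ccccc2)ccc1OCc1ccccc1 | intermediate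
43 | CNP0186558.3: (3S,4S)-3-({3-[(1S,2S)-1,3-dihydroxy-1-(4-hydroxy-3-methoxyphenyl)propan-2-yl]-4-hydroxy-5-methoxyphenyl}methyl)-4-{[(2R,3S)-2-(4-hydroxy-3-methoxyphenyl)-3-(hydroxymethyl)-7-methoxy-2,3-dihydro-1-benzofuran-5-yl]methyl}oxolan-2-one | COc1cc([C@@H](O)[C@H](CO)c2cc(C[C@@H]3C(=O)OC[C@H]3Cc3cc(OC)c4c(c3)[C@@H](CO)[C@H](c3ccc(O)c(OC)c3)O4)cc(OC)c2O)ccc1O | target

## Step count and risks

Total step count: 28. Longest linear sequence: 20 steps (steps 4 to 14, 16 to 20, 25 to 28, from 5-bromovanillin).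

The three steps most likely to fail:

1. Step 25 (three-component coupling). Direct transfer of the alkenyl group to palladium may outrun the 1,2-metallate shift; oxidative addition at the ortho-benzyloxy aryl bromide may be slow or the cationic palladium may be poisoned by bromide; the alkylpalladium may lose the β-silyloxy group; facial selectivity may erode. The fallback builds the arm by allylboration instead. It sets out from 26 and comes back at 42. Stille vinylation of 26 (tributyl(vinyl)stannane, Pd(PPh3)4, toluene, 100 °C) should give the styrene F1. Cross-metathesis with allylboronic acid pinacol ester (second-generation Hoveyda–Grubbs catalyst, CH2Cl2, 40 °C) should give the (E)-3-arylallyl boronate F2. Allylboration of 4-benzyloxy-3-methoxybenzaldehyde catalysed by a chiral phosphoric acid (TRIP, toluene, −30 °C) runs through a chair transition state, so the E boronate should give the anti homoallylic alcohol F3 with the catalyst choosing the aldehyde face. OsO4/NaIO4 cleavage to the aldehyde F4 and immediate NaBH4 reduction should give the diol F5, and Bu4NF/AcOH then gives 42.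

2. Step 9 (carbene C–H insertion). Enantio-induction with the tert-butyl ester may be insufficient, or carbene dimerisation and attack on the electron-rich benzyl ring may compete. The fallback replaces asymmetric catalysis by resolution. It sets out from 10 and comes back at 13. Insertion with achiral Rh2(OAc)4 (CH2Cl2, rt) should give 11 and 12 together with their enantiomers, the ent-cis ester F6 and the ent-trans ester F7. t-BuOK equilibration converts the cis esters into the trans pair, and LiAlH4 gives 13 with its enantiomer, the ent-alcohol F8. Esterification with (S)-2-methoxy-2-phenylacetic acid (DCC, DMAP) gives the diastereomeric esters F9 (from 13) and F10 (from F8), which are separated by chromatography or crystallisation. K2CO3/MeOH on F9 returns 13.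

3. Step 28 (hydrogenolysis). Over-reduction may occur: cleavage of the benzylic C1–OH bond of the arm or of the benzylic C2–O bond of the dihydrobenzofuran may compete with O-debenzylation. The fallback moves the hydrogenolysis ahead of the oxidation, so that no acyclic benzylic carbinol is exposed to palladium and hydrogen. It sets out from 40 and comes back at 43. H2, Pd/C (EtOAc, rt) on 40 should give the triphenol boronate F11, whose benzylic C–B bond is inert to hydrogenolysis. H2O2/NaHCO3 then gives the triphenol bis-silyl ether F12, and Bu4NF/AcOH gives 43.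

Further compounds

F1 | step 25 | (3S,4S)-3-{[4-(benzyloxy)-3-ethenyl-5-methoxyphenyl]methyl}-4-(DHB-methyl)oxolan-2-one | C=Cc1cc(C[C@@H]2C(=O)OC[C@H]2Cc2cc(OC)c3c(c2)[C@@H](CO[Si](c4ccccc4)(c4ccccc4)C(C)(C)C)[C@H](c2ccc(OCc4ccccc4)c(OC)c2)O3)cc(OC)c1OCc1ccccc1
F2 | step 25 | pinacol (E)-3-aryl-allylboronate of the lactone fragment | CC1(C)OB(OC1(C)C)C/C=C/c1cc(C[C@@H]2C(=O)OC[C@H]2Cc2cc(OC)c3c(c2)[C@@H](CO[Si](c4ccccc4)(c4ccccc4)C(C)(C)C)[C@H](c2ccc(OCc4ccccc4)c(OC)c2)O3)cc(OC)c1OCc1ccccc1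
F3 | step 25 | anti homoallylic alcohol (1-Ar-1-hydroxybut-3-en-2-yl arm, configured as the target arm) | COc1cc([C@@H](O)[C@H](C=C)c2cc(C[C@@H]3C(=O)OC[C@H]3Cc3cc(OC)c4c(c3)[C@@H](CO[Si](c5ccccc5)(c5ccccc5)C(C)(C)C)[C@H](c3ccc(OCc5ccccc5)c(OC)c3)O4)cc(OC)c2OCc2ccccc2)ccc1OCc1ccccc1
F4 | step 25 | β-hydroxy aldehyde from cleavage of F3 | COc1cc([C@@H](O)[C@H](C=O)c2cc(C[C@@H]3C(=O)OC[C@H]3Cc3cc(OC)c4c(c3)[C@@H](CO[Si](c5ccccc5)(c5ccccc5)C(C)(C)C)[C@H](c3ccc(OCc5ccccc5)c(OC)c3)O4)cc(OC)c2OCc2ccccc2)ccc1OCc1ccccc1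
F5 | step 25 | 1,3-diol arm with the TBDPS ether retained on the dihydrobenzofuran | COc1cc([C@@H](O)[C@H](CO)c2cc(C[C@@H]3C(=O)OC[C@H]3Cc3cc(OC)c4c(c3)[C@@H](CO[Si](c5ccccc5)(c5ccccc5)C(C)(C)C)[C@H](c3ccc(OCc5ccccc5)c(OC)c3)O4)cc(OC)c2OCc2ccccc2)ccc1OCc1ccccc1
F6 | step 9 | tert-butyl (2S,3R)-2-Ar-5-{[(tert-butyldimethylsilyl)oxy]methyl}-7-methoxy-2,3-dihydro-1-benzofuran-3-carboxylate (enantiomer of 11) | CC(C)(C)[Si](C)(C)OCc1cc(OC)c2c(c1)[C@@H](C(=O)OC(C)(C)C)[C@@H](c1ccc(OCc3ccccc3)c(OC)c1)O2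
F7 | step 9 | tert-butyl (2S,3S)-2-Ar-5-{[(tert-butyldimethylsilyl)oxy]methyl}-7-methoxy-2,3-dihydro-1-benzofuran-3-carboxylate (enantiomer of 12) | CC(C)(C)[Si](C)(C)OCc1cc(OC)c2c(c1)[C@H](C(=O)OC(C)(C)C)[C@@H](c1ccc(OCc3ccccc3)c(OC)c1)O2
F8 | step 9 | [(2S,3R)-2-Ar-5-{[(tert-butyldimethylsilyl)oxy]methyl}-7-methoxy-2,3-dihydro-1-benzofuran-3-yl]methanol (enantiomer of 13) | CC(C)(C)[Si](C)(C)OCc1cc(OC)c2c(c1)[C@H](CO)[C@@H](c1ccc(OCc3ccccc3)c(OC)c1)O2
F9 | step 9 | (S)-2-methoxy-2-phenylacetate of 13 | CC(C)(C)[Si](C)(C)OCc1cc(OC)c2c(c1)[C@@H](COC(=O)[C@@H](OC)c1ccccc1)[C@H](c1ccc(OCc3ccccc3)c(OC)c1)O2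
F10 | step 9 | (S)-2-methoxy-2-phenylacetate of F8 | CC(C)(C)[Si](C)(C)OCc1cc(OC)c2c(c1)[C@H](COC(=O)[C@@H](OC)c1ccccc1)[C@@H](c1ccc(OCc3ccccc3)c(OC)c1)O2
F11 | step 28 | triphenol secondary B(mac) boronate (40 without its three benzyl groups) | COc1cc([C@@H](B5O[C@@]6(C)c7cccc8cccc(c78)[C@@]6(C)O5)[C@H](CO[Si](C)(C)C(C)(C)C)c2cc(C[C@@H]3C(=O)OC[C@H]3Cc3cc(OC)c4c(c3)[C@@H](CO[Si](c5ccccc5)(c5ccccc5)C(C)(C)C)[C@H](c3ccc(O)c(OC)c3)O4)cc(OC)c2O)ccc1O
F12 | step 28 | triphenol secondary alcohol with both silyl ethers (41 without its three benzyl groups) | COc1cc([C@@H](O)[C@H](CO[Si](C)(C)C(C)(C)C)c2cc(C[C@@H]3C(=O)OC[C@H]3Cc3cc(OC)c4c(c3)[C@@H](CO[Si](c5ccccc5)(c5ccccc5)C(C)(C)C)[C@H](c3ccc(O)c(OC)c3)O4)cc(OC)c2O)ccc1O
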